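(All runs were generated by integration on assumed constants, and the scatter is random.)

Before any ratio is carried across from the old runs, a choice has to be made: does the charge of D change the course of the flask, or does it drop out when everything is counted as fractions of the charge?

| flask | D | remark | time |
|---|---|---|---|
| birch | 13 mM | run made earlier |  |
| larch | 28 mM | run made earlier |  |
| flask | 19 mM |  | 2.5 d |

| run | time / d | J / % | E / % |
|---|---|---|---|
| birch | 0.833 | 3.2 | 16.2 |
| birch | 1.67 | 8.9 | 23.7 |
| birch | 2.50 | 13.4 | 26.5 |
| birch | 3.00 | 16.2 | 29.5 |
| larch | 0.417 | 1.1 | 10.3 |
| larch | 1.04 | 5.7 | 19.0 |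
| larch | 2.08 | 11.1 | 26.0 |
| larch | 3.00 | 16.1 | 28.5 |

(each reading ± 0.5 percentage points)

- ratio of J to E at 1.5 h
- ratio of J to E at 10 h
- ratio of J to E at 2.5 d

- the analysis behind the earlier runs scatters by 0.5 percentage points, standard deviation

Two extreme flasks can be solved in the head. If the rate ignored the charge (order zero), the fraction converted at a given time would scale inversely with the charge, so the larch run would reach 0.464 of the birch fraction. If the rate followed the charge (first order), it would reach the same fraction as the birch run.

At 3.00 d, counting J and E together, the larch run stands 1.1 percentage points below the birch run, and a difference of four readings scatters by 1 point. The measure is the apparent reaction order: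

order = 1 + ln(larch fraction / birch fraction) / ln(larch charge / birch charge) = 0.968

Within that scatter the readings lie at the first-order end, and a charge of 19 mM, less than larch and more than birch, stands inside the tested span. Ratios can be read straight across:

at 2.5 d: birch reading, 0.506

at 10 h: larch reading, 0.107

at 1.5 h: no reading exists; J lags behind E, so taking the ratio as proportional to time gives 0.0160

The forecast gave 0.016, 0.1 and 0.5, with the ground: “the kinetics look first-order”.

The flask gives 0.0171, 0.108 and 0.497.

    E ⇌ J (K = 1.10, k = 0.0230 h⁻¹)
    D ⇌ E (K = 1.70, k = 0.0120 h⁻¹)
    J ⇌ G (K = 0.590, k = 0.0190 h⁻¹)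

The order reading of 0.968 puts conversion at 48 mM at 0.971 of that in the flask, and the neighbouring flask keeps D at 55%, as the flask does (55%), with the ratio again 0.497. At 2.50 d the flask makes J 2.84 times faster than it uses it up, each step taken net, and E 1.34 times faster. At 25.0 d the flask holds J at 32.9% and E at 30.0%.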